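**Assumption:** germacrane numbering of the target (C1–C15, lactone C12–O–C6) is used for positions in all intermediates; C11 epimers of the two aminomethyl adducts are carried as mixtures because C11 becomes sp2 again. The route is a paper design and has not been run.

**Retrosynthetic overview**
1. C1–OOH: SN2 (inversion) of a perketal-protected hydroperoxide on the (1S)-allylic mesylate, with the lactone methylene masked as its Me2NH adduct; C1 is set by CBS reduction of the C1 enone.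
2. Ten-membered ring: intramolecular Ni/Cr (Nozaki–Hiyama–Kishi) closure of C1–C10 from a 2-bromoalkene and a C1 aldehyde.
3. C8–C9: chromium-mediated 2-bromoallylation of a C8 aldehyde (sets C8); angelate by mixed-anhydride acylation; C13 by Eschenmoser methylenation.
4. Key fragment union C6–C7: intermolecular Evans syn-aldol of a succinate imide with Z-enal 8 (from neryl acetate), lactonising in the same pot (sets C6 and C7).
5. Ring order: γ-lactone first, ten-membered carbocycle second.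

**Route**

Step 1
Reactants: 1 neryl acetate
Product: 2 6,7-epoxyneryl acetate (racemic at the epoxide)
Conditions: mCPBA (1.05 equiv), NaHCO3, CH2Cl2, 0 °C
Reagents that add atoms: mCPBA OOC(=O)c1cccc(Cl)c1
Why: Prilezhaev epoxidation picks the electron-rich 6,7-alkene over the 2,3-alkene that is deactivated by the allylic acetate, and the epoxide stereocentre is erased in step 2.

Step 2
Reactants: 2 6,7-epoxyneryl acetate
Product: 4 (2Z)-3-methyl-6-oxohex-2-en-1-yl acetate, via diol 3 (not isolated)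
Conditions: H5IO6 (1.2 equiv), THF/H2O, 0 °C → rt
Reagents that add atoms: water O (in intermediate 3 only)
Why: Acid-promoted epoxide hydrolysis then Malaprade glycol cleavage removes the terminal carbons as acetone and leaves the Z-trisubstituted alkene untouched.

Step 3
Reactants: 4 (2Z)-3-methyl-6-oxohex-2-en-1-yl acetate
Product: 5 (2Z)-6-hydroxy-3-methylhex-2-en-1-yl acetate
Conditions: NaBH4 (0.5 equiv), MeOH, 0 °C, 15 min
Reagents that add atoms: none
Why: Chemoselective borohydride reduction of the aldehyde in the presence of the acetate.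

Step 4
Reactants: 5 (2Z)-6-hydroxy-3-methylhex-2-en-1-yl acetate
Product: 6 (2Z)-6-[(tert-butyldiphenylsilyl)oxy]-3-methylhex-2-en-1-yl acetate
Conditions: TBDPSCl, imidazole, DMF, rt
Reagents that add atoms: tert-butyl(chloro)diphenylsilane CC(C)(C)[Si](Cl)(c1ccccc1)c1ccccc1
Why: Silylation of the primary alcohol gives an ether that survives every step up to step 17.

Step 5
Reactants: 6 (2Z)-6-[(tert-butyldiphenylsilyl)oxy]-3-methylhex-2-en-1-yl acetate
Product: 7 (2Z)-6-[(tert-butyldiphenylsilyl)oxy]-3-methylhex-2-en-1-ol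
Conditions: K2CO3 (0.2 equiv), MeOH, rt
Reagents that add atoms: none
Why: Base-catalysed transesterification frees the allylic alcohol without touching the silyl ether.

Step 6
Reactants: 7 (2Z)-6-[(tert-butyldiphenylsilyl)oxy]-3-methylhex-2-en-1-ol
Product: 8 (2Z)-6-[(tert-butyldiphenylsilyl)oxy]-3-methylhex-2-enal
Conditions: TEMPO (10 mol%), PhI(OAc)2 (1.1 equiv), CH2Cl2, rt
Reagents that add atoms: none
Why: Oxoammonium (TEMPO) oxidation is neutral, so the neral-type Z-enal forms without isomerisation to E.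

Step 7
Reactants: 9 (4S)-4-benzyl-1,3-oxazolidin-2-one; 10 methyl 4-chloro-4-oxobutanoate
Product: 11 methyl 4-[(4S)-4-benzyl-2-oxo-1,3-oxazolidin-3-yl]-4-oxobutanoate
Conditions: Et3N (1.3 equiv), DMAP (10 mol%), CH2Cl2, 0 °C → rt
Reagents that add atoms: none
Why: DMAP-catalysed N-acylation puts the Evans auxiliary on the succinate half-ester.

Step 8
Reactants: 11 succinate imide; 8 Z-enal
Product: 14 (4S)-4-benzyl-3-{[(2R,3S)-2-[(1Z)-5-[(tert-butyldiphenylsilyl)oxy]-2-methylpent-1-en-1-yl]-5-oxooxolan-3-yl]carbonyl}-1,3-oxazolidin-2-one, via boron enolate 12 (not isolated), via boron aldolate 13 (not isolated)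
Conditions: Bu2BOTf (1.1 equiv), Et3N (1.3 equiv), CH2Cl2, −78 → 0 °C; then 8, −78 → 0 °C; pH 7 buffer; then PPTS (cat.), CH2Cl2, rt
Reagents that add atoms: dibutylboron triflate CCCCB(CCCC)OS(=O)(=O)C(F)(F)F (in intermediates 12 and 13 only)
Why: Evans syn-aldol through the Z-boron enolate and a Zimmerman–Traxler chair, anti to the benzyl group, sets C6 (R) and C7 (S in the imide), and the aldolate oxygen then closes on the methyl ester to give the trans γ-lactone.

Step 9
Reactants: 14 lactone imide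
Product: 15 S-ethyl (2R,3S)-2-[(1Z)-5-[(tert-butyldiphenylsilyl)oxy]-2-methylpent-1-en-1-yl]-5-oxooxolane-3-carbothioate
Conditions: EtSH (3 equiv), n-BuLi (2.5 equiv), THF, 0 °C, 30 min
Reagents that add atoms: ethanethiol CCS
Why: Thiolate transacylation at the exocyclic imide carbonyl gives the thioester and returns the auxiliary, while any thiolate opening of the lactone is reversible.

Step 10
Reactants: 15 lactone thioester
Product: 16 (2R,3S)-2-[(1Z)-5-[(tert-butyldiphenylsilyl)oxy]-2-methylpent-1-en-1-yl]-5-oxooxolane-3-carbaldehyde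
Conditions: Et3SiH (3 equiv), 10% Pd/C (5 mol%), acetone, rt; used crude
Reagents that add atoms: none
Why: Fukuyama reduction gives the aldehyde under neutral conditions, so the epimerisable C7 centre, the lactone and the trisubstituted alkene are preserved.

Step 11
Reactants: 16 lactone aldehyde; 17 2,3-dibromopropene
Product: 19 (4R,5R)-4-[(1S)-3-bromo-1-hydroxybut-3-en-1-yl]-5-[(1Z)-5-[(tert-butyldiphenylsilyl)oxy]-2-methylpent-1-en-1-yl]oxolan-2-one, via 2-bromoallylchromium reagent 18 (not isolated)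
Conditions: CrCl2 (4 equiv), oxazoline–sulfonamide ligand N-[2-(4-isopropyl-4,5-dihydro-1,3-oxazol-2-yl)-6-methylphenyl]methanesulfonamide (4.4 equiv, the enantiomer matched to Si-face addition), Et3N (4.4 equiv), THF, rt; then 17 (2 equiv) and 16, 0 °C
Reagents that add atoms: CrCl2 Cl[Cr]Cl (in intermediate 18 only)
Why: Nozaki–Hiyama allylation in which divalent chromium inserts only into the allylic C–Br bond (the vinylic one needs nickel) and the allylchromium adds through a closed transition state to the Si face of C8 (Felkin–Anh, anti to the C6 branch, reinforced by the chiral ligand) to give the (8S)-carbinol.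

Step 12
Reactants: 19 bromoallyl carbinol
Product: 20 (4S,5R)-4-[(1S)-3-bromo-1-[(triethylsilyl)oxy]but-3-en-1-yl]-5-[(1Z)-5-[(tert-butyldiphenylsilyl)oxy]-2-methylpent-1-en-1-yl]oxolan-2-one
Conditions: TESOTf, 2,6-lutidine, CH2Cl2, −78 °C
Reagents that add atoms: triethylsilyl triflate CC[Si](CC)(CC)OS(=O)(=O)C(F)(F)F
Why: Silyl protection of the C8 hydroxyl lets the lactone be enolised cleanly in step 13.

Step 13
Reactants: 20 TES ether
Product: 22 (4S,5R)-4-[(1S)-3-bromo-1-[(triethylsilyl)oxy]but-3-en-1-yl]-3-[(dimethylamino)methyl]-5-[(1Z)-5-[(tert-butyldiphenylsilyl)oxy]-2-methylpent-1-en-1-yl]oxolan-2-one (C11 epimers), via lithium enolate 21 (not isolated)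
Conditions: LiN(iPr)2 (LDA, 1.15 equiv), THF, −78 °C; then CH2=NMe2 iodide (3 equiv), −78 °C → rt
Reagents that add atoms: Eschenmoser's salt C=[N+](C)C.[I-]; lithium diisopropylamide [Li+].CC(C)[N-]C(C)C (lithium in intermediate 21 only)
Why: Mannich reaction of the lactone enolate with Eschenmoser's salt adds C13 at C11, whose configuration is irrelevant because C11 becomes sp2 in step 14.

Step 14
Reactants: 22 Mannich base
Product: 24 (4S,5R)-4-[(1S)-3-bromo-1-[(triethylsilyl)oxy]but-3-en-1-yl]-3-methylidene-5-[(1Z)-5-[(tert-butyldiphenylsilyl)oxy]-2-methylpent-1-en-1-yl]oxolan-2-one, via ammonium iodide 23 (not isolated)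
Conditions: MeI (10 equiv), THF, rt; concentrate; sat. aq NaHCO3/CH2Cl2, rt
Reagents that add atoms: iodomethane CI (in intermediate 23 only)
Why: Exhaustive methylation then E1cB (Hofmann-type) loss of trimethylamine gives the exocyclic methylene, which is safe from migration into the ring now that C8 is a carbinol and C7–H is no longer acidic.

Step 15
Reactants: 24 methylene lactone TES ether
Product: 25 (4R,5R)-4-[(1S)-3-bromo-1-hydroxybut-3-en-1-yl]-3-methylidene-5-[(1Z)-5-[(tert-butyldiphenylsilyl)oxy]-2-methylpent-1-en-1-yl]oxolan-2-one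
Conditions: AcOH/THF/H2O (3:1:1), rt
Reagents that add atoms: none
Why: Mild acidic desilylation removes the secondary TES ether and leaves the primary TBDPS ether.

Step 16
Reactants: 25 C8 carbinol; 26 angelic acid
Product: 28 (1S)-3-bromo-1-[(2R,3R)-2-{(1Z)-5-[(tert-butyldiphenylsilyl)oxy]-2-methylpent-1-en-1-yl}-4-methylidene-5-oxooxolan-3-yl]but-3-en-1-yl (2Z)-2-methylbut-2-enoate, via mixed anhydride 27 (not isolated)
Conditions: 26 (3 equiv), 2,4,6-trichlorobenzoyl chloride (3 equiv), Et3N (3 equiv), toluene, rt, 2 h; then 25, 75 °C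
Reagents that add atoms: 2,4,6-trichlorobenzoyl chloride O=C(Cl)c1c(Cl)cc(Cl)cc1Cl (in intermediate 27 only)
Why: Yamaguchi-type mixed-anhydride acylation without a nucleophilic catalyst esterifies the hindered carbinol with retention at C8 and without isomerising the angelate to the tiglate.

Step 17
Reactants: 28 angelate silyl ether
Product: 29 (1S)-3-bromo-1-[(2R,3R)-2-[(1Z)-5-hydroxy-2-methylpent-1-en-1-yl]-4-methylidene-5-oxooxolan-3-yl]but-3-en-1-yl (2Z)-2-methylbut-2-enoate
Conditions: HF·pyridine, pyridine, THF, 0 °C → rt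
Reagents that add atoms: none
Why: Buffered fluoride desilylation frees the primary alcohol and leaves both Michael acceptors untouched.

Step 18
Reactants: 29 primary alcohol
Product: 30 (1S)-3-bromo-1-[(2R,3R)-2-[(1Z)-2-methyl-5-oxopent-1-en-1-yl]-4-methylidene-5-oxooxolan-3-yl]but-3-en-1-yl (2Z)-2-methylbut-2-enoate
Conditions: Dess–Martin periodinane, NaHCO3, CH2Cl2, 0 °C → rt
Reagents that add atoms: none
Why: Dess–Martin oxidation gives the aldehyde under neutral buffered conditions.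

Step 19
Reactants: 30 bromoalkene aldehyde
Product: 32 (6R,7R,8S)-8-angeloyloxy-1-hydroxygermacra-4Z,10(14),11(13)-trien-12,6-olide (C1 epimers), via alkenylchromium species 31 (not isolated)
Conditions: CrCl2 (8 equiv), NiCl2 (2 mol%), degassed DMSO/THF (3:1), rt, 30 added by syringe pump over 12 h (final 2 mM)
Reagents that add atoms: CrCl2 Cl[Cr]Cl (in intermediate 31 only)
Why: Intramolecular Nozaki–Hiyama–Kishi reaction in which zerovalent nickel inserts into the alkenyl bromide and the derived alkenylchromium adds only to the aldehyde, closing the ten-membered ring at C1–C10 with the Z-alkene and trans-lactone as turn elements; the C1 configuration formed here is erased in step 20.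

Step 20
Reactants: 32 macrocyclic allylic alcohol
Product: 33 (6R,7R,8S)-8-angeloyloxy-1-oxogermacra-4Z,10(14),11(13)-trien-12,6-olide
Conditions: Dess–Martin periodinane, NaHCO3, CH2Cl2, 0 °C; used at once
Reagents that add atoms: none
Why: Dess–Martin oxidation converges both C1 epimers to one enone.

Step 21
Reactants: 33 C1 enone
Product: 34 (1S,6R,7R,8S)-8-angeloyloxy-1-hydroxygermacra-4Z,10(14),11(13)-trien-12,6-olide
Conditions: (R)-2-methyl-CBS-oxazaborolidine (0.5 equiv), catecholborane (1.5 equiv), toluene, −78 °C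
Reagents that add atoms: none
Why: Corey–Bakshi–Shibata reduction with the (R)-catalyst, the branched alkenyl side acting as the large group, gives the (1S)-allylic alcohol under reagent control.

Step 22
Reactants: 34 (1S)-allylic alcohol
Product: 35 (1S,6R,7R,8S)-8-angeloyloxy-13-(dimethylamino)-1-hydroxygermacra-4Z,10(14)-dien-12,6-olide (C11 epimers)
Conditions: Me2NH (2 M in THF, 5 equiv), THF, 0 °C → rt
Reagents that add atoms: dimethylamine CNC
Why: Aza-Michael addition masks the lactone methylene (the hindered angelate does not react) so that it never meets peroxide anion in step 24.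

Step 23
Reactants: 36 2,3-dimethylbut-2-ene
Product: 37 2-methoxyprop-2-yl hydroperoxide
Conditions: O3, MeOH/CH2Cl2, −78 °C; used as a solution
Reagents that add atoms: ozone [O-][O+]=O; methanol CO
Why: Ozonolysis in methanol, in which the Criegee carbonyl oxide is trapped by methanol to give the perketal hydroperoxide.

Step 24
Reactants: 35 amine-masked (1S)-alcohol; 37 2-methoxyprop-2-yl hydroperoxide
Product: 39 (1R,6R,7R,8S)-8-angeloyloxy-13-(dimethylamino)-1-[(2-methoxypropan-2-yl)peroxy]germacra-4Z,10(14)-dien-12,6-olide, via mesylate 38 (not isolated)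
Conditions: MsCl (1.5 equiv), Et3N (2 equiv), CH2Cl2, −30 °C, 20 min; then 37 (3 equiv), CsOH·H2O (2.5 equiv), DMF, 0 °C
Reagents that add atoms: methanesulfonyl chloride CS(=O)(=O)Cl (in intermediate 38 only)
Why: Mesylation then SN2 displacement by the peroxy anion (an alpha-effect nucleophile) inverts C1 from S to R and forms the C–O–O bond as an acid-labile perketal.

Step 25
Reactants: 39 amine-masked perketal
Product: 41 (1R,6R,7R,8S)-8-angeloyloxy-1-[(2-methoxypropan-2-yl)peroxy]germacra-4Z,10(14),11(13)-trien-12,6-olide, via ammonium iodide 40 (not isolated)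
Conditions: MeI (10 equiv), THF/MeOH, rt; concentrate; sat. aq NaHCO3/CH2Cl2, rt
Reagents that add atoms: iodomethane CI (in intermediate 40 only)
Why: Quaternisation then E1cB (Hofmann-type) loss of trimethylamine regenerates the lactone methylene under conditions that leave the peroxyketal intact.

Step 26
Reactants: 41 perketal of the target
Product: 42 (1R,6R,7R,8S)-8-angeloyloxy-1-hydroperoxygermacra-4Z,10(14),11(13)-trien-12,6-olide (target)
Conditions: AcOH/THF/H2O (4:2:1), rt
Reagents that add atoms: none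
Why: Mild acidic hydrolysis of the peroxyketal releases the free hydroperoxide without touching the esters, the lactone methylene or the C1 stereocentre.

**Compound list**

1 | neryl acetate, (2Z)-3,7-dimethylocta-2,6-dien-1-yl acetate | CC(=O)OC/C=C(/C)CCC=C(C)C | starting material
2 | 6,7-epoxyneryl acetate (racemic at the epoxide) | CC(=O)OC/C=C(/C)CCC1OC1(C)C | intermediate
3 | (2Z)-6,7-dihydroxy-3,7-dimethyloct-2-en-1-yl acetate (racemic diol) | CC(=O)OC/C=C(/C)CCC(O)C(C)(C)O | intermediate (not isolated)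
4 | (2Z)-3-methyl-6-oxohex-2-en-1-yl acetate | CC(=O)OC/C=C(/C)CCC=O | intermediate
5 | (2Z)-6-hydroxy-3-methylhex-2-en-1-yl acetate | CC(=O)OC/C=C(/C)CCCO | intermediate
6 | (2Z)-6-[(tert-butyldiphenylsilyl)oxy]-3-methylhex-2-en-1-yl acetate | CC(=O)OC/C=C(/C)CCCO[Si](c1ccccc1)(c1ccccc1)C(C)(C)C | intermediate
7 | (2Z)-6-[(tert-butyldiphenylsilyl)oxy]-3-methylhex-2-en-1-ol | OC/C=C(/C)CCCO[Si](c1ccccc1)(c1ccccc1)C(C)(C)C | intermediate
8 | (2Z)-6-[(tert-butyldiphenylsilyl)oxy]-3-methylhex-2-enal | O=C/C=C(/C)CCCO[Si](c1ccccc1)(c1ccccc1)C(C)(C)C | intermediate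
9 | (4S)-4-benzyl-1,3-oxazolidin-2-one | O=C1N[C@@H](Cc2ccccc2)CO1 | starting material
10 | methyl 4-chloro-4-oxobutanoate | COC(=O)CCC(Cl)=O | starting material
11 | methyl 4-[(4S)-4-benzyl-2-oxo-1,3-oxazolidin-3-yl]-4-oxobutanoate | COC(=O)CCC(=O)N1[C@@H](Cc2ccccc2)COC1=O | intermediate
12 | dibutylboron (Z)-enolate of 11 | COC(=O)C/C=C(\OB(CCCC)CCCC)N1[C@@H](Cc2ccccc2)COC1=O | intermediate (not isolated)
13 | dibutylboron syn-aldolate (6R,7S), open-chain methyl ester | COC(=O)C[C@H](C(=O)N1[C@@H](Cc2ccccc2)COC1=O)[C@@H](/C=C(/C)CCCO[Si](c1ccccc1)(c1ccccc1)C(C)(C)C)OB(CCCC)CCCC | intermediate (not isolated)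
14 | (4S)-4-benzyl-3-{[(2R,3S)-2-[(1Z)-5-[(tert-butyldiphenylsilyl)oxy]-2-methylpent-1-en-1-yl]-5-oxooxolan-3-yl]carbonyl}-1,3-oxazolidin-2-one (trans lactone imide) | O=C1C[C@H](C(=O)N2[C@@H](Cc3ccccc3)COC2=O)[C@@H](/C=C(/C)CCCO[Si](c2ccccc2)(c2ccccc2)C(C)(C)C)O1 | intermediate
15 | S-ethyl (2R,3S)-2-[(1Z)-5-[(tert-butyldiphenylsilyl)oxy]-2-methylpent-1-en-1-yl]-5-oxooxolane-3-carbothioate | O=C1C[C@H](C(=O)SCC)[C@@H](/C=C(/C)CCCO[Si](c2ccccc2)(c2ccccc2)C(C)(C)C)O1 | intermediate
16 | (2R,3S)-2-[(1Z)-5-[(tert-butyldiphenylsilyl)oxy]-2-methylpent-1-en-1-yl]-5-oxooxolane-3-carbaldehyde | O=C1C[C@H](C=O)[C@@H](/C=C(/C)CCCO[Si](c2ccccc2)(c2ccccc2)C(C)(C)C)O1 | intermediate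
17 | 2,3-dibromopropene | C=C(Br)CBr | starting material
18 | (2-bromoprop-2-en-1-yl)chromium dichloride (ligand-bound in the flask) | C=C(Br)C[Cr](Cl)Cl | intermediate (not isolated)
19 | (4R,5R)-4-[(1S)-3-bromo-1-hydroxybut-3-en-1-yl]-5-[(1Z)-5-[(tert-butyldiphenylsilyl)oxy]-2-methylpent-1-en-1-yl]oxolan-2-one | O=C1C[C@H]([C@@H](O)CC(Br)=C)[C@@H](/C=C(/C)CCCO[Si](c2ccccc2)(c2ccccc2)C(C)(C)C)O1 | intermediate
20 | (4S,5R)-4-[(1S)-3-bromo-1-[(triethylsilyl)oxy]but-3-en-1-yl]-5-[(1Z)-5-[(tert-butyldiphenylsilyl)oxy]-2-methylpent-1-en-1-yl]oxolan-2-one | O=C1C[C@H]([C@@H](O[Si](CC)(CC)CC)CC(Br)=C)[C@@H](/C=C(/C)CCCO[Si](c2ccccc2)(c2ccccc2)C(C)(C)C)O1 | intermediate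
21 | lithium enolate of 20 | [Li]OC1=C[C@H]([C@@H](O[Si](CC)(CC)CC)CC(Br)=C)[C@@H](/C=C(/C)CCCO[Si](c2ccccc2)(c2ccccc2)C(C)(C)C)O1 | intermediate (not isolated)
22 | 3-[(dimethylamino)methyl] derivative of 20 (C11 epimers; C6 R, C7 S, C8 S) | O=C1C(CN(C)C)[C@H]([C@@H](O[Si](CC)(CC)CC)CC(Br)=C)[C@@H](/C=C(/C)CCCO[Si](c2ccccc2)(c2ccccc2)C(C)(C)C)O1 | intermediate
23 | trimethylammonium iodide of 22 | O=C1C(C[N+](C)(C)C)[C@H]([C@@H](O[Si](CC)(CC)CC)CC(Br)=C)[C@@H](/C=C(/C)CCCO[Si](c2ccccc2)(c2ccccc2)C(C)(C)C)O1.[I-] | intermediate (not isolated)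
24 | (4S,5R)-4-[(1S)-3-bromo-1-[(triethylsilyl)oxy]but-3-en-1-yl]-3-methylidene-5-[(1Z)-5-[(tert-butyldiphenylsilyl)oxy]-2-methylpent-1-en-1-yl]oxolan-2-one | O=C1C(=C)[C@H]([C@@H](O[Si](CC)(CC)CC)CC(Br)=C)[C@@H](/C=C(/C)CCCO[Si](c2ccccc2)(c2ccccc2)C(C)(C)C)O1 | intermediate
25 | (4R,5R)-4-[(1S)-3-bromo-1-hydroxybut-3-en-1-yl]-3-methylidene-5-[(1Z)-5-[(tert-butyldiphenylsilyl)oxy]-2-methylpent-1-en-1-yl]oxolan-2-one | O=C1C(=C)[C@H]([C@@H](O)CC(Br)=C)[C@@H](/C=C(/C)CCCO[Si](c2ccccc2)(c2ccccc2)C(C)(C)C)O1 | intermediate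
26 | angelic acid, (2Z)-2-methylbut-2-enoic acid | C/C=C(/C)C(=O)O | starting material
27 | angelic 2,4,6-trichlorobenzoic anhydride | C/C=C(/C)C(=O)OC(=O)c1c(Cl)cc(Cl)cc1Cl | intermediate (not isolated)
28 | (1S)-3-bromo-1-[(2R,3R)-2-{(1Z)-5-[(tert-butyldiphenylsilyl)oxy]-2-methylpent-1-en-1-yl}-4-methylidene-5-oxooxolan-3-yl]but-3-en-1-yl (2Z)-2-methylbut-2-enoate | O=C1C(=C)[C@H]([C@@H](OC(=O)/C(C)=C\C)CC(Br)=C)[C@@H](/C=C(/C)CCCO[Si](c2ccccc2)(c2ccccc2)C(C)(C)C)O1 | intermediate
29 | (1S)-3-bromo-1-[(2R,3R)-2-[(1Z)-5-hydroxy-2-methylpent-1-en-1-yl]-4-methylidene-5-oxooxolan-3-yl]but-3-en-1-yl (2Z)-2-methylbut-2-enoate | O=C1C(=C)[C@H]([C@@H](OC(=O)/C(C)=C\C)CC(Br)=C)[C@@H](/C=C(/C)CCCO)O1 | intermediate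
30 | (1S)-3-bromo-1-[(2R,3R)-2-[(1Z)-2-methyl-5-oxopent-1-en-1-yl]-4-methylidene-5-oxooxolan-3-yl]but-3-en-1-yl (2Z)-2-methylbut-2-enoate | O=C1C(=C)[C@H]([C@@H](OC(=O)/C(C)=C\C)CC(Br)=C)[C@@H](/C=C(/C)CCC=O)O1 | intermediate
31 | alkenylchromium dichloride species from 30 (Cr in place of Br at C10) | O=C1C(=C)[C@H]([C@@H](OC(=O)/C(C)=C\C)CC([Cr](Cl)Cl)=C)[C@@H](/C=C(/C)CCC=O)O1 | intermediate (not isolated)
32 | (6R,7R,8S)-8-angeloyloxy-1-hydroxygermacra-4Z,10(14),11(13)-trien-12,6-olide (C1 epimers) | C=C1C(=O)O[C@@H]2/C=C(/C)CCC(O)C(=C)C[C@H](OC(=O)/C(C)=C\C)[C@@H]12 | intermediate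
33 | (6R,7R,8S)-8-angeloyloxy-1-oxogermacra-4Z,10(14),11(13)-trien-12,6-olide | C=C1C(=O)O[C@@H]2/C=C(/C)CCC(=O)C(=C)C[C@H](OC(=O)/C(C)=C\C)[C@@H]12 | intermediate
34 | (1S,6R,7R,8S)-8-angeloyloxy-1-hydroxygermacra-4Z,10(14),11(13)-trien-12,6-olide | C=C1C(=O)O[C@@H]2/C=C(/C)CC[C@H](O)C(=C)C[C@H](OC(=O)/C(C)=C\C)[C@@H]12 | intermediate
35 | (1S,6R,7R,8S)-8-angeloyloxy-13-(dimethylamino)-1-hydroxygermacra-4Z,10(14)-dien-12,6-olide (C11 epimers) | CN(C)CC1C(=O)O[C@@H]2/C=C(/C)CC[C@H](O)C(=C)C[C@H](OC(=O)/C(C)=C\C)[C@@H]12 | intermediate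
36 | 2,3-dimethylbut-2-ene | CC(C)=C(C)C | starting material
37 | 2-methoxyprop-2-yl hydroperoxide | COC(C)(C)OO | intermediate
38 | (1S)-mesylate of 35 | CN(C)CC1C(=O)O[C@@H]2/C=C(/C)CC[C@H](OS(C)(=O)=O)C(=C)C[C@H](OC(=O)/C(C)=C\C)[C@@H]12 | intermediate (not isolated)
39 | (1R,6R,7R,8S)-8-angeloyloxy-13-(dimethylamino)-1-[(2-methoxypropan-2-yl)peroxy]germacra-4Z,10(14)-dien-12,6-olide | CN(C)CC1C(=O)O[C@@H]2/C=C(/C)CC[C@@H](OOC(C)(C)OC)C(=C)C[C@H](OC(=O)/C(C)=C\C)[C@@H]12 | intermediate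
40 | trimethylammonium iodide of 39 | C[N+](C)(C)CC1C(=O)O[C@@H]2/C=C(/C)CC[C@@H](OOC(C)(C)OC)C(=C)C[C@H](OC(=O)/C(C)=C\C)[C@@H]12.[I-] | intermediate (not isolated)
41 | (1R,6R,7R,8S)-8-angeloyloxy-1-[(2-methoxypropan-2-yl)peroxy]germacra-4Z,10(14),11(13)-trien-12,6-olide | C=C1C(=O)O[C@@H]2/C=C(/C)CC[C@@H](OOC(C)(C)OC)C(=C)C[C@H](OC(=O)/C(C)=C\C)[C@@H]12 | intermediate
42 | (1R,6R,7R,8S)-8-angeloyloxy-1-hydroperoxygermacra-4Z,10(14),11(13)-trien-12,6-olide | C=C1C(=O)O[C@@H]2/C=C(/C)CC[C@@H](OO)C(=C)C[C@H](OC(=O)/C(C)=C\C)[C@@H]12 | target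

**Totals**

Total step count: 26 (25 on the line to the target plus step 23, which makes reagent 37).
Longest linear sequence: 24 steps (steps 1–6, 8–22 and 24–26, from neryl acetate).

**Three steps most likely to fail, with fallbacks**

Step 11 (C8 configuration in the 2-bromoallylation). The aldehyde is α-branched and β-oxygenated, and the sense of the ligand must be confirmed on the first run. The fallback sets out from 16 and comes back at 19. Compound 16 is treated with reagent 18 made from 17 and CrCl2 in THF without any ligand, which gives 19 together with its (8R)-epimer F1. F1 is separated and inverted by a Mitsunobu reaction with chloroacetic acid (PPh3, DIAD, toluene, 0 °C) to the (8S)-chloroacetate F2. The chloroacetyl group is then removed with thiourea and NaHCO3 in EtOH at 50 °C, which leaves the lactone alone and delivers 19. Both epimers of the addition therefore end up as 19.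

Step 19 (ten-membered ring closure). Transannular strain, oligomerisation, or nickel insertion into the allylic lactone C–O bond could defeat it. The fallback sets out from 25 and comes back at 33; it cyclises before the bulky ester is on C8 and then tells the two carbinols apart by chemoselective oxidation. HF·pyridine removes the silyl group of 25 to give the diol F3. TEMPO/PhI(OAc)2 oxidises only the primary alcohol to the hydroxy aldehyde F4. CrCl2/NiCl2 in DMSO at high dilution converts F4 through the alkenylchromium species F5 into the macrocyclic diol F6. MnO2 in CH2Cl2 oxidises only the allylic C1 carbinol of F6 to the hydroxy enone F7. Acylation of F7 with mixed anhydride 27 (toluene, 75 °C) gives 33.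

Step 24 (peroxide SN2 at the ring allylic mesylate). SN2′ attack at C14, elimination to a diene, or attack of the peroxy anion on the esters could compete. The fallback sets out from 34 and comes back at 42; it uses no base and no masking, so steps 22–26 are not needed. Alcohol 34 is converted (MsCl, Et3N, CH2Cl2, −40 °C) into the mesylate F8, which is treated at once with a large excess of anhydrous H2O2 in Et2O at −40 → 0 °C. Neutral hydrogen peroxide does not epoxidise the enoates, and direct displacement with inversion gives 42. Stereochemical leakage through ionisation is the price of this shorter path.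

**Further compounds**

F1 | step 11 | (4R,5R)-4-[(1R)-3-bromo-1-hydroxybut-3-en-1-yl]-5-[(1Z)-5-[(tert-butyldiphenylsilyl)oxy]-2-methylpent-1-en-1-yl]oxolan-2-one, the (8R)-epimer of 19 | O=C1C[C@H]([C@H](O)CC(Br)=C)[C@@H](/C=C(/C)CCCO[Si](c2ccccc2)(c2ccccc2)C(C)(C)C)O1
F2 | step 11 | (8S)-chloroacetate of 19 | O=C1C[C@H]([C@@H](OC(=O)CCl)CC(Br)=C)[C@@H](/C=C(/C)CCCO[Si](c2ccccc2)(c2ccccc2)C(C)(C)C)O1
F3 | step 19 | (4R,5R)-4-[(1S)-3-bromo-1-hydroxybut-3-en-1-yl]-5-[(1Z)-5-hydroxy-2-methylpent-1-en-1-yl]-3-methylideneoxolan-2-one (diol) | O=C1C(=C)[C@H]([C@@H](O)CC(Br)=C)[C@@H](/C=C(/C)CCCO)O1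
F4 | step 19 | (4R,5R)-4-[(1S)-3-bromo-1-hydroxybut-3-en-1-yl]-5-[(1Z)-2-methyl-5-oxopent-1-en-1-yl]-3-methylideneoxolan-2-one (hydroxy aldehyde) | O=C1C(=C)[C@H]([C@@H](O)CC(Br)=C)[C@@H](/C=C(/C)CCC=O)O1
F5 | step 19 | alkenylchromium dichloride species from F4 (Cr in place of Br) | O=C1C(=C)[C@H]([C@@H](O)CC([Cr](Cl)Cl)=C)[C@@H](/C=C(/C)CCC=O)O1
F6 | step 19 | (6R,7R,8S)-1,8-dihydroxygermacra-4Z,10(14),11(13)-trien-12,6-olide (C1 epimers) | C=C1C(=O)O[C@@H]2/C=C(/C)CCC(O)C(=C)C[C@H](O)[C@@H]12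
F7 | step 19 | (6R,7R,8S)-8-hydroxy-1-oxogermacra-4Z,10(14),11(13)-trien-12,6-olide | C=C1C(=O)O[C@@H]2/C=C(/C)CCC(=O)C(=C)C[C@H](O)[C@@H]12
F8 | step 24 | (1S)-mesylate of 34 | C=C1C(=O)O[C@@H]2/C=C(/C)CC[C@H](OS(C)(=O)=O)C(=C)C[C@H](OC(=O)/C(C)=C\C)[C@@H]12
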